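**Strategy.** The chroman is disconnected at the benzylic C4–C4a bond. In the aromatic ring (ring A), C4a is the only unsubstituted carbon ortho to O1 and it lies para to the C7 oxygen. A Lewis acid can therefore make C4a attack the primary carbon of an (R)-epoxide tethered to O1 through the gem-dimethyl carbon C2. This one 6-endo Friedel–Crafts closure forms the pyran ring (ring B) and releases the C3 hydroxyl with its configuration untouched. The precursor is the mono-triisopropylsilyl ether of 2-prenyl-5-styrylresorcinol whose other oxygen carries a 2-[(2R)-oxiran-2-yl]propan-2-yl group.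

Key step: step 12

Remark (assumption): C3 of the target is R by CIP analysis. The (2S)-chlorohydrin 16 and the (2R)-epoxide 17 have the same spatial arrangement; the descriptor changes only because CH2Cl outranks the quaternary carbon. Prenyl = 3-methylbut-2-en-1-yl; styryl = (E)-2-phenylethenyl; chroman numbering is used for 18 and 19.

Step 1
Reactants: 1 methyl 3,5-dihydroxybenzoate
Product: 2 methyl 3,5-bis(methoxymethoxy)benzoate
Conditions: MOMCl (2.5 equiv), iPr2NEt (3 equiv), CH2Cl2, 0 °C → rt
Reagents that add atoms: chloromethyl methyl ether, COCCl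
Why: Williamson-type O-alkylation of both phenols by the reactive α-chloro ether gives the bis-acetal that later directs metalation, and the ester is inert to the amine base.

Step 2
Reactants: 2 methyl 3,5-bis(methoxymethoxy)benzoate
Product: 3 [3,5-bis(methoxymethoxy)phenyl]methanol
Conditions: LiAlH4 (1.0 equiv), THF, 0 °C; then H2O
Reagents that add atoms: none
Why: Hydride reduction of the ester with LiAlH4 should stop cleanly at the benzyl alcohol, since the acetal protecting groups are stable to hydride and base.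

Step 3
Reactants: 3 [3,5-bis(methoxymethoxy)phenyl]methanol; 4 prenyl bromide (1-bromo-3-methylbut-2-ene)
Product: 6 [3,5-bis(methoxymethoxy)-4-(3-methylbut-2-en-1-yl)phenyl]methanol, via C4-lithiated lithium alkoxide 5 (not isolated)
Conditions: n-BuLi (2.3 equiv), THF, −20 → 0 °C; then CuBr·SMe2 (10 mol %), 4 (1.3 equiv), −40 °C → rt
Reagents that add atoms: prenyl bromide 4, CC(C)=CCBr
Why: Directed ortho-metalation: after the alkoxide forms, n-BuLi removes the proton at C4, which is acidified and chelated by both flanking MOM ethers, and copper-catalysed allylic substitution at the primary carbon of prenyl bromide installs the prenyl group.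

Step 4
Reactants: 6 [3,5-bis(methoxymethoxy)-4-(3-methylbut-2-en-1-yl)phenyl]methanol
Product: 7 3,5-bis(methoxymethoxy)-4-(3-methylbut-2-en-1-yl)benzaldehyde
Conditions: activated MnO2 (10 equiv), CH2Cl2, rt
Reagents that add atoms: none
Why: Heterogeneous MnO2 oxidation is selective for benzylic alcohols and should leave the prenyl alkene and the acetals untouched.

Step 5
Reactants: 7 3,5-bis(methoxymethoxy)-4-(3-methylbut-2-en-1-yl)benzaldehyde; 8 diethyl benzylphosphonate
Product: 9 1,3-bis(methoxymethoxy)-2-(3-methylbut-2-en-1-yl)-5-[(E)-2-phenylethenyl]benzene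
Conditions: 8 (1.2 equiv), KOtBu (1.3 equiv), THF, 0 °C → rt
Reagents that add atoms: diethyl benzylphosphonate 8, CCOP(=O)(Cc1ccccc1)OCC
Why: Horner–Wadsworth–Emmons olefination of an aryl aldehyde with a benzylphosphonate anion reliably gives the E stilbene because the anti oxyanion intermediate eliminates preferentially.

Step 6
Reactants: 9 1,3-bis(methoxymethoxy)-2-(3-methylbut-2-en-1-yl)-5-[(E)-2-phenylethenyl]benzene
Product: 10 2-(3-methylbut-2-en-1-yl)-5-[(E)-2-phenylethenyl]benzene-1,3-diol (2-prenyl-5-styrylresorcinol)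
Conditions: TsOH·H2O (0.3 equiv), MeOH, rt → 40 °C
Reagents that add atoms: none
Why: Acid-catalysed transacetalisation to methanol removes both MOM groups under conditions mild enough that the ortho-prenyl phenol should not cyclise.

Step 7
Reactants: 10 2-prenyl-5-styrylresorcinol; 11 ethyl 2-bromo-2-methylpropanoate
Product: 12 ethyl 2-{3-hydroxy-2-(3-methylbut-2-en-1-yl)-5-[(E)-2-phenylethenyl]phenoxy}-2-methylpropanoate
Conditions: 11 (0.9 equiv), K2CO3 (1.5 equiv), DMF, 60 °C, N2; recovered 10 recycled
Reagents that add atoms: ethyl 2-bromo-2-methylpropanoate 11, CCOC(=O)C(C)(C)Br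
Why: Williamson-type phenoxide O-alkylation at the carbonyl-activated tertiary bromide builds the aryl tert-alkyl ether; the two hydroxyls are equivalent by symmetry, so only one mono-ether can form and a slight deficit of bromide limits double alkylation.

Step 8
Reactants: 12 ethyl 2-{3-hydroxy-2-prenyl-5-styrylphenoxy}-2-methylpropanoate
Product: 13 ethyl 2-methyl-2-{2-(3-methylbut-2-en-1-yl)-5-[(E)-2-phenylethenyl]-3-[(triisopropylsilyl)oxy]phenoxy}propanoate
Conditions: TIPSOTf (1.2 equiv), 2,6-lutidine (2 equiv), CH2Cl2, 0 °C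
Reagents that add atoms: triisopropylsilyl trifluoromethanesulfonate, CC(C)[Si](C(C)C)(C(C)C)OS(=O)(=O)C(F)(F)F
Why: Silylation with the silyl triflate and a hindered pyridine base is fast enough for the prenyl-flanked phenol and gives a group that tolerates organolithium, borane, hydride base and Lewis acid in the following steps.

Step 9
Reactants: 13 ethyl 2-methyl-2-{2-prenyl-5-styryl-3-[(triisopropylsilyl)oxy]phenoxy}propanoate
Product: 15 1-chloro-3-methyl-3-{2-(3-methylbut-2-en-1-yl)-5-[(E)-2-phenylethenyl]-3-[(triisopropylsilyl)oxy]phenoxy}butan-2-one, via lithium hemiketal alkoxide 14 (not isolated)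
Conditions: ClCH2I (2.0 equiv), MeLi·LiBr (1.9 equiv), THF/Et2O, −78 °C; AcOH, −78 °C → rt
Reagents that add atoms: chloroiodomethane, ClCI
Why: Carbenoid homologation of an ester: chloromethyllithium formed by iodine–lithium exchange adds once, and the α-aryloxy-chelated tetrahedral alkoxide 14 should persist at −78 °C and collapse to the chloromethyl ketone only on acidic quench.

Step 10
Reactants: 15 1-chloro-3-methyl-3-(aryloxy)butan-2-one
Product: 16 (2S)-1-chloro-3-methyl-3-{2-(3-methylbut-2-en-1-yl)-5-[(E)-2-phenylethenyl]-3-[(triisopropylsilyl)oxy]phenoxy}butan-2-ol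
Conditions: (S)-2-methyl-CBS-oxazaborolidine (0.2 equiv), catecholborane (1.5 equiv), toluene, −78 → −40 °C; then MeOH, aq. NaHCO3
Reagents that add atoms: none
Why: Corey–Bakshi–Shibata reduction: the (S)-oxazaborolidine binds the carbonyl with the tertiary CMe2(OAr) group as the large and CH2Cl as the small substituent, so hydride should reach the face that gives the 2S carbinol, while catecholborane at low temperature spares both alkenes.

Step 11
Reactants: 16 (2S)-chlorohydrin
Product: 17 triisopropyl{2-(3-methylbut-2-en-1-yl)-3-({2-[(2R)-oxiran-2-yl]propan-2-yl}oxy)-5-[(E)-2-phenylethenyl]phenoxy}silane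
Conditions: NaH (1.2 equiv), THF, 0 °C → rt
Reagents that add atoms: none
Why: Intramolecular Williamson closure (3-exo-tet) of the alkoxide onto the primary chloride forms the epoxide without touching the carbinol C–O bond, so the centre keeps its arrangement, and the non-nucleophilic base spares the aryl silyl ether.

Step 12
Reactants: 17 (R)-epoxy tert-alkyl aryl ether
Product: 18 (3R)-2,2-dimethyl-8-(3-methylbut-2-en-1-yl)-5-[(E)-2-phenylethenyl]-7-[(triisopropylsilyl)oxy]-3,4-dihydro-2H-chromen-3-ol
Conditions: Sc(OTf)3 (10 mol %), CH2Cl2 (0.02 M), −20 °C → rt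
Reagents that add atoms: none
Why: Sc(OTf)3 coordinates the epoxide oxygen, and C4a of ring A, activated by the ortho ether oxygen O1 and the para silyloxy group at C7, attacks the primary epoxide carbon in an SN2-like electrophilic aromatic substitution, after which loss of the C4a proton restores aromaticity and frees the C3 alcohol. The closest known reaction type is the Lewis-acid-promoted intramolecular Friedel–Crafts epoxy–arene cyclisation of aryl glycidyl ethers to 3-chromanols. Ring B closes in the 6-endo mode, so that the attacked carbon becomes C4 and the carbinol carbon becomes C3 of the new pyran ring. No stereocentre is created: the C3–O bond is never broken, so the R centre set in step 10 is carried into 18 unchanged. The step needs regioselectivity for the primary terminus over 5-exo attack at C3, which is secured because C3 is neopentyl-like next to the quaternary C2 and inductively deactivated by O1; on the arene, C8 is blocked by prenyl, so C4a is the only ortho carbon within reach, and the gem-dimethyl group favours the folded conformer. The silyl ether prevents acid-induced phenol–prenyl cyclisation, and the non-nucleophilic triflate cannot open the epoxide to a halohydrin.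

Step 13
Reactants: 18 7-O-triisopropylsilyl chromanol
Product: 19 (3R)-2,2-dimethyl-8-(3-methylbut-2-en-1-yl)-5-[(E)-2-phenylethenyl]-3,4-dihydro-2H-chromene-3,7-diol (target)
Conditions: Bu4NF (1.2 equiv), AcOH (1.2 equiv), THF, 0 °C
Reagents that add atoms: none
Why: Fluoride-induced desilylation of the aryl silyl ether is driven by Si–F bond formation, and the acetic acid buffer keeps the electron-rich phenol from being exposed as its phenoxide.

**Compound list**
1 | methyl 3,5-dihydroxybenzoate | COC(=O)c1cc(O)cc(O)c1 | starting material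
2 | methyl 3,5-bis(methoxymethoxy)benzoate | COCOc1cc(cc(OCOC)c1)C(=O)OC | intermediate
3 | [3,5-bis(methoxymethoxy)phenyl]methanol | COCOc1cc(CO)cc(OCOC)c1 | intermediate
4 | prenyl bromide (1-bromo-3-methylbut-2-ene) | CC(C)=CCBr | starting material
5 | lithium [4-lithio-3,5-bis(methoxymethoxy)phenyl]methanolate | [Li]OCc1cc(OCOC)c([Li])c(OCOC)c1 | intermediate
6 | [3,5-bis(methoxymethoxy)-4-(3-methylbut-2-en-1-yl)phenyl]methanol | COCOc1cc(CO)cc(OCOC)c1CC=C(C)C | intermediate
7 | 3,5-bis(methoxymethoxy)-4-(3-methylbut-2-en-1-yl)benzaldehyde | COCOc1cc(C=O)cc(OCOC)c1CC=C(C)C | intermediate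
8 | diethyl benzylphosphonate | CCOP(=O)(Cc1ccccc1)OCC | starting material
9 | 1,3-bis(methoxymethoxy)-2-(3-methylbut-2-en-1-yl)-5-[(E)-2-phenylethenyl]benzene | COCOc1cc(/C=C/c2ccccc2)cc(OCOC)c1CC=C(C)C | intermediate
10 | 2-(3-methylbut-2-en-1-yl)-5-[(E)-2-phenylethenyl]benzene-1,3-diol | CC(C)=CCc1c(O)cc(/C=C/c2ccccc2)cc1O | intermediate
11 | ethyl 2-bromo-2-methylpropanoate | CCOC(=O)C(C)(C)Br | starting material
12 | ethyl 2-{3-hydroxy-2-(3-methylbut-2-en-1-yl)-5-[(E)-2-phenylethenyl]phenoxy}-2-methylpropanoate | CCOC(=O)C(C)(C)Oc1cc(/C=C/c2ccccc2)cc(O)c1CC=C(C)C | intermediate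
13 | ethyl 2-methyl-2-{2-(3-methylbut-2-en-1-yl)-5-[(E)-2-phenylethenyl]-3-[(triisopropylsilyl)oxy]phenoxy}propanoate | CCOC(=O)C(C)(C)Oc1cc(/C=C/c2ccccc2)cc(O[Si](C(C)C)(C(C)C)C(C)C)c1CC=C(C)C | intermediate
14 | lithium 1-chloro-2-ethoxy-3-methyl-3-{2-prenyl-5-styryl-3-[(triisopropylsilyl)oxy]phenoxy}butan-2-olate (configuration at the transient hemiketal carbon undefined) | CCOC(O[Li])(CCl)C(C)(C)Oc1cc(/C=C/c2ccccc2)cc(O[Si](C(C)C)(C(C)C)C(C)C)c1CC=C(C)C | intermediate
15 | 1-chloro-3-methyl-3-{2-(3-methylbut-2-en-1-yl)-5-[(E)-2-phenylethenyl]-3-[(triisopropylsilyl)oxy]phenoxy}butan-2-one | ClCC(=O)C(C)(C)Oc1cc(/C=C/c2ccccc2)cc(O[Si](C(C)C)(C(C)C)C(C)C)c1CC=C(C)C | intermediate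
16 | (2S)-1-chloro-3-methyl-3-{2-(3-methylbut-2-en-1-yl)-5-[(E)-2-phenylethenyl]-3-[(triisopropylsilyl)oxy]phenoxy}butan-2-ol | CC(C)=CCc1c(O[Si](C(C)C)(C(C)C)C(C)C)cc(/C=C/c2ccccc2)cc1OC(C)(C)[C@H](O)CCl | intermediate
17 | triisopropyl{2-(3-methylbut-2-en-1-yl)-3-({2-[(2R)-oxiran-2-yl]propan-2-yl}oxy)-5-[(E)-2-phenylethenyl]phenoxy}silane | CC(C)=CCc1c(O[Si](C(C)C)(C(C)C)C(C)C)cc(/C=C/c2ccccc2)cc1OC(C)(C)[C@H]1CO1 | intermediate
18 | (3R)-2,2-dimethyl-8-(3-methylbut-2-en-1-yl)-5-[(E)-2-phenylethenyl]-7-[(triisopropylsilyl)oxy]-3,4-dihydro-2H-chromen-3-ol | CC(C)=CCc1c(O[Si](C(C)C)(C(C)C)C(C)C)cc(/C=C/c2ccccc2)c2c1OC(C)(C)[C@H](O)C2 | intermediate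
19 | (3R)-2,2-dimethyl-8-(3-methylbut-2-en-1-yl)-5-[(E)-2-phenylethenyl]-3,4-dihydro-2H-chromene-3,7-diol | CC(C)=CCc1c(O)cc(/C=C/c2ccccc2)c2c1OC(C)(C)[C@H](O)C2 | target

**Step count.** Total: 13 steps. Longest linear sequence: 13 steps (1 → 19).

**Steps most likely to fail**

Step 12. The Lewis acid may instead trigger reaction at the prenyl alkene, loss of the silyl ether followed by phenol–prenyl cyclisation, or opening at the internal epoxide carbon. In that case ring B would be built by a propargyl Claisen sequence. Setting out from 10, monosilylation (TIPSCl, imidazole, DMF, 0 °C) would give 2-prenyl-5-styryl-3-[(triisopropylsilyl)oxy]phenol F1. O-Alkylation with 3-chloro-3-methylbut-1-yne (DBU, CuCl2 cat., MeCN, 0 °C) would give the aryl 1,1-dimethylpropargyl ether F2. Heating in N,N-diethylaniline at about 140 °C should bring about propargyl Claisen rearrangement, 1,5-hydrogen shift and 6π-electrocyclisation at C4a, the only free ortho carbon, to give the 2,2-dimethyl-2H-chromene F3. Jacobsen–Katsuki epoxidation with (R,R)-(salen)MnCl [salen = N,N′-bis(3,5-di-tert-butylsalicylidene)-1,2-cyclohexanediamine], NaOCl and 4-phenylpyridine N-oxide should select the conjugated cis alkene over the isolated prenyl and the trans stilbene alkenes and give the (3R,4R)-3,4-epoxychroman F4. Hydride opening at the benzylic C4 with LiBHEt3 (THF, 0 °C) leaves the C3–O bond intact and rejoins the route at 18.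

Step 10. Facial discrimination between CH2Cl and the CMe2(OAr) group may be insufficient, or borane may add to the alkenes. The centre would then be secured by resolution. Setting out from 15, NaBH4 (MeOH/THF, 0 °C) would give the racemic chlorohydrin F5, and NaH in THF would close it to the racemic epoxide F6. Hydrolytic kinetic resolution with water (0.55 equiv) and the (salen)Co(OAc) enantiomer that consumes the S epoxide should convert that enantiomer into the (2S)-diol F7 and leave the R epoxide, which rejoins the route at 17. By analogy with simple terminal epoxides the (S,S) catalyst is expected to be the right one; this sense assignment is from memory and would be checked on the racemate first.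

Step 9. The tetrahedral adduct may collapse early, leading to a second carbenoid addition, or the hindered ester may convert incompletely. Setting out from 13, aminolysis with MeNH(OMe)·HCl and iPrMgCl (THF, −20 → 0 °C) would give the N-methoxy-N-methylamide F8. Chloromethyllithium (ClCH2I, MeLi·LiBr, −78 °C) adds only once to such amides because the five-membered lithium chelate survives until quench, and this rejoins the route at 15.

**Further compounds**
F1 | step 12 | 2-(3-methylbut-2-en-1-yl)-5-[(E)-2-phenylethenyl]-3-[(triisopropylsilyl)oxy]phenol | CC(C)=CCc1c(O)cc(/C=C/c2ccccc2)cc1O[Si](C(C)C)(C(C)C)C(C)C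
F2 | step 12 | triisopropyl{3-[(2-methylbut-3-yn-2-yl)oxy]-2-(3-methylbut-2-en-1-yl)-5-[(E)-2-phenylethenyl]phenoxy}silane | CC(C)=CCc1c(O[Si](C(C)C)(C(C)C)C(C)C)cc(/C=C/c2ccccc2)cc1OC(C)(C)C#C
F3 | step 12 | {[2,2-dimethyl-8-(3-methylbut-2-en-1-yl)-5-[(E)-2-phenylethenyl]-2H-chromen-7-yl]oxy}triisopropylsilane | CC(C)=CCc1c(O[Si](C(C)C)(C(C)C)C(C)C)cc(/C=C/c2ccccc2)c2c1OC(C)(C)C=C2
F4 | step 12 | (3R,4R)-3,4-epoxy-2,2-dimethyl-8-(3-methylbut-2-en-1-yl)-5-[(E)-2-phenylethenyl]-7-[(triisopropylsilyl)oxy]chroman | CC(C)=CCc1c(O[Si](C(C)C)(C(C)C)C(C)C)cc(/C=C/c2ccccc2)c2c1OC(C)(C)[C@@H]1O[C@H]21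
F5 | step 10 | racemic 1-chloro-3-methyl-3-{2-(3-methylbut-2-en-1-yl)-5-[(E)-2-phenylethenyl]-3-[(triisopropylsilyl)oxy]phenoxy}butan-2-ol | CC(C)=CCc1c(O[Si](C(C)C)(C(C)C)C(C)C)cc(/C=C/c2ccccc2)cc1OC(C)(C)C(O)CCl
F6 | step 10 | racemic triisopropyl{2-(3-methylbut-2-en-1-yl)-3-{[2-(oxiran-2-yl)propan-2-yl]oxy}-5-[(E)-2-phenylethenyl]phenoxy}silane | CC(C)=CCc1c(O[Si](C(C)C)(C(C)C)C(C)C)cc(/C=C/c2ccccc2)cc1OC(C)(C)C1CO1
F7 | step 10 | (2S)-3-methyl-3-{2-(3-methylbut-2-en-1-yl)-5-[(E)-2-phenylethenyl]-3-[(triisopropylsilyl)oxy]phenoxy}butane-1,2-diol | CC(C)=CCc1c(O[Si](C(C)C)(C(C)C)C(C)C)cc(/C=C/c2ccccc2)cc1OC(C)(C)[C@@H](O)CO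
F8 | step 9 | N-methoxy-N,2-dimethyl-2-{2-(3-methylbut-2-en-1-yl)-5-[(E)-2-phenylethenyl]-3-[(triisopropylsilyl)oxy]phenoxy}propanamide | CON(C)C(=O)C(C)(C)Oc1cc(/C=C/c2ccccc2)cc(O[Si](C(C)C)(C(C)C)C(C)C)c1CC=C(C)C
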